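**Retrosynthetic overview**
1. Target 18 ⇐ tricyclic isoxazoline 15: N–O hydrogenolysis and imine hydrolysis unmask the C4 ketone and the carbinol OH; debenzylation frees the phenols and turns the 2‑O‑benzyl acetal into the lactol.
2. 15 ⇐ (Z)-styryl mixed acetal 12: an intramolecular nitrile oxide–alkene cycloaddition closes the pyranone ring and the isoxazoline ring together. The Z geometry sets C3 against the carbinol carbon, and the (S)-acetal carbon (future C2) sets the face.
3. 12 ⇐ 11 (E→Z photoisomerisation) ⇐ 9 + 10 (cross-metathesis) ⇐ 6 + 8 (Pd-catalysed asymmetric hydroalkoxylation of benzyloxyallene).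
4. 6 ⇐ 2,4,6-trihydroxytoluene 1 (formylation, selective dibenzylation, bromination, Cu-methoxylation).
5. Ring order: both benzene rings are bought; pyranone and isoxazoline form in one step; the isoxazoline is opened last.

Assumption: the target is the single 2S lactol anomer as drawn (it may equilibrate with its anomer in solution), and the (S,S)-Trost ligand is taken as the antipode that gives the (S)-acetal in step 6; if the sense is opposite, the (R,R)-ligand is used and nothing else changes.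

**Route**

Step 1
Reactants: 1 2,4,6-trihydroxytoluene
Product: 3 2,4,6-trihydroxy-3-methylbenzaldehyde, via iminium chloride 2 (not isolated)
Conditions: POCl3 (1.2 equiv), DMF, EtOAc, 0 °C → rt; then H2O, 60 °C
Reagents that add atoms: N,N-dimethylformamide CN(C)C=O; water O
Why: Vilsmeier–Haack formylation; the two free ring positions are equivalent and the first formyl group deactivates the ring against a second.

Step 2
Reactants: 3 2,4,6-trihydroxy-3-methylbenzaldehyde
Product: 4 4,6-bis(benzyloxy)-2-hydroxy-3-methylbenzaldehyde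
Conditions: BnBr (2.05 equiv), K2CO3 (2.2 equiv), DMF, 0 °C → rt
Reagents that add atoms: benzyl bromide BrCc1ccccc1
Why: Williamson etherification; the para OH is the most acidic, the second benzyl goes to the unhindered 6‑OH, and the 2‑OH between Me and CHO stays free because it is hindered and chelated to the aldehyde.

Step 3
Reactants: 4 4,6-bis(benzyloxy)-2-hydroxy-3-methylbenzaldehyde
Product: 5 4,6-bis(benzyloxy)-5-bromo-2-hydroxy-3-methylbenzaldehyde
Conditions: NBS (1.05 equiv), MeCN, 0 °C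
Reagents that add atoms: N-bromosuccinimide O=C1CCC(=O)N1Br
Why: electrophilic aromatic bromination at the only free ring position, which is para to the free OH and flanked by two ether oxygens.

Step 4
Reactants: 5 4,6-bis(benzyloxy)-5-bromo-2-hydroxy-3-methylbenzaldehyde
Product: 6 4,6-bis(benzyloxy)-2-hydroxy-5-methoxy-3-methylbenzaldehyde
Conditions: NaOMe (5 equiv), CuBr (20 mol%), EtOAc (cat.), DMF/MeOH, 110 °C
Reagents that add atoms: sodium methoxide [Na+].[O-]C
Why: copper-catalysed Ullmann-type methoxylation of the aryl bromide (the bromovanillin → syringaldehyde reaction type); the non-enolisable aldehyde is shielded as its electron-rich phenoxide.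

Step 5
Reactants: 7 benzyl propargyl ether
Product: 8 benzyloxyallene [(propa-1,2-dien-1-yloxy)methyl]benzene
Conditions: KOtBu (0.3 equiv), THF, 0 °C → rt
Reagents that add atoms: none
Why: base-catalysed propargyl → allenyl ether isomerisation, which stops at the alkoxyallene.

Step 6
Reactants: 6 4,6-bis(benzyloxy)-2-hydroxy-5-methoxy-3-methylbenzaldehyde; 8 benzyloxyallene
Product: 9 4,6-bis(benzyloxy)-2-{[(1S)-1-(benzyloxy)prop-2-en-1-yl]oxy}-5-methoxy-3-methylbenzaldehyde
Conditions: Pd2(dba)3·CHCl3 (2.5 mol%), (S,S)-DACH-phenyl Trost ligand (7.5 mol%), Et3N (1 equiv), 8 (1.5 equiv), CH2Cl2, rt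
Reagents that add atoms: none
Why: Pd-catalysed asymmetric hydroalkoxylation of an alkoxyallene; hydropalladation gives an alkoxy-π-allyl-Pd and the phenoxide attacks the oxygen-bearing terminus inside the chiral pocket, which sets the (S)-O,O-acetal carbon that becomes C2.

Step 7
Reactants: 9 the (S)-vinyl acetal; 10 4-(benzyloxy)styrene
Product: 11 4,6-bis(benzyloxy)-2-{[(1S,2E)-1-(benzyloxy)-3-[4-(benzyloxy)phenyl]prop-2-en-1-yl]oxy}-5-methoxy-3-methylbenzaldehyde
Conditions: Hoveyda–Grubbs II (5 mol%), 10 (3 equiv), 1,4-benzoquinone (10 mol%), CH2Cl2, 40 °C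
Reagents that add atoms: none
Why: olefin cross-metathesis of an acrolein-acetal-type olefin with a styrene is E-selective, leaves the acetal stereocentre untouched, and tolerates the aldehyde.

Step 8
Reactants: 11 the (S,E)-styryl acetal
Product: 12 4,6-bis(benzyloxy)-2-{[(1S,2Z)-1-(benzyloxy)-3-[4-(benzyloxy)phenyl]prop-2-en-1-yl]oxy}-5-methoxy-3-methylbenzaldehyde
Conditions: fac-Ir(ppy)3 (1 mol%), 450 nm LEDs, degassed MeCN, rt; Z isomer separated on Et3N-washed silica, E recycled
Reagents that add atoms: none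
Why: triplet energy-transfer E→Z isomerisation of a β-substituted styrene; the Z isomer is twisted out of conjugation by A(1,3) strain with the branched acetal carbon, is no longer sensitised, and accumulates, with the stereocentre not involved.

Step 9
Reactants: 12 the (S,Z)-styryl acetal
Product: 15 (3S,3aR,4S)-4,7,9-tris(benzyloxy)-3-[4-(benzyloxy)phenyl]-8-methoxy-6-methyl-3a,4-dihydro-3H-chromeno[4,3-c][1,2]oxazole, via aldoxime 13 (not isolated), via nitrile oxide 14 (not isolated)
Conditions: NH2OH (50% aq., 1.1 equiv), THF, rt; then CH2Cl2, aq. NaOCl (1.5 equiv), 0 → 35 °C; recrystallise 15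
Reagents that add atoms: hydroxylamine NO
Why: oxime formation, hypochlorite oxidation to a persistent 2,6-dialkoxyaryl nitrile oxide and intramolecular nitrile oxide–alkene cycloaddition close the pyran and isoxazoline rings in one operation; suprafacial addition to the Z-olefin fixes the C3a/C3 relationship, and A(1,3) strain holds the acetal C–H in the olefin plane with the OBn group anti to the incoming dipole, so the (S)-acetal carbon steers the dipole to one face and gives (3S,3aR,4S).

Step 10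
Reactants: 15 the tricyclic isoxazoline
Product: 18 (2S,3R)-2,5,7-trihydroxy-3-[(S)-hydroxy(4-hydroxyphenyl)methyl]-6-methoxy-8-methylchroman-4-one, via β-hydroxy ketimine 16 (not isolated), via tetrabenzyl β-hydroxy ketone 17 (not isolated)
Conditions: H2 (1 atm), Raney Ni, B(OH)3 (3 equiv), THF/MeOH/H2O 5:5:1, rt; filter through Celite; then H2 (1 atm), 20% Pd(OH)2/C, rt
Reagents that add atoms: water O
Why: Raney-nickel hydrogenolysis of the isoxazoline N–O bond with boric-acid-buffered imine hydrolysis unmasks the aldol, and Pd-catalysed hydrogenolysis then removes the three aryl benzyl ethers and the anomeric O-benzyl group under near-neutral conditions, so only N–O and O–CH2Ph bonds break and the 2S, 3R and carbinol S centres are delivered unchanged.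

**Compound list**
1 | 2,4,6-trihydroxytoluene | Cc1c(O)cc(O)cc1O | starting material
2 | (2,4,6-trihydroxy-3-methylbenzylidene)dimethyliminium chloride | Cc1c(O)cc(O)c(C=[N+](C)C)c1O.[Cl-] | intermediate
3 | 2,4,6-trihydroxy-3-methylbenzaldehyde | Cc1c(O)cc(O)c(C=O)c1O | intermediate
4 | 4,6-bis(benzyloxy)-2-hydroxy-3-methylbenzaldehyde | Cc1c(OCc2ccccc2)cc(OCc2ccccc2)c(C=O)c1O | intermediate
5 | 4,6-bis(benzyloxy)-5-bromo-2-hydroxy-3-methylbenzaldehyde | Cc1c(OCc2ccccc2)c(Br)c(OCc2ccccc2)c(C=O)c1O | intermediate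
6 | 4,6-bis(benzyloxy)-2-hydroxy-5-methoxy-3-methylbenzaldehyde | COc1c(OCc2ccccc2)c(C)c(O)c(C=O)c1OCc1ccccc1 | intermediate
7 | benzyl propargyl ether | C#CCOCc1ccccc1 | starting material
8 | benzyloxyallene | C=C=COCc1ccccc1 | intermediate
9 | 4,6-bis(benzyloxy)-2-{[(1S)-1-(benzyloxy)prop-2-en-1-yl]oxy}-5-methoxy-3-methylbenzaldehyde | COc1c(OCc2ccccc2)c(C)c(O[C@H](OCc2ccccc2)C=C)c(C=O)c1OCc1ccccc1 | intermediate
10 | 4-(benzyloxy)styrene | C=Cc1ccc(OCc2ccccc2)cc1 | starting material
11 | 4,6-bis(benzyloxy)-2-{[(1S,2E)-1-(benzyloxy)-3-[4-(benzyloxy)phenyl]prop-2-en-1-yl]oxy}-5-methoxy-3-methylbenzaldehyde | COc1c(OCc2ccccc2)c(C)c(O[C@H](OCc2ccccc2)/C=C/c2ccc(OCc3ccccc3)cc2)c(C=O)c1OCc1ccccc1 | intermediate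
12 | 4,6-bis(benzyloxy)-2-{[(1S,2Z)-1-(benzyloxy)-3-[4-(benzyloxy)phenyl]prop-2-en-1-yl]oxy}-5-methoxy-3-methylbenzaldehyde | COc1c(OCc2ccccc2)c(C)c(O[C@H](OCc2ccccc2)/C=C\c2ccc(OCc3ccccc3)cc2)c(C=O)c1OCc1ccccc1 | intermediate
13 | (E)-oxime of 12 | COc1c(OCc2ccccc2)c(C)c(O[C@H](OCc2ccccc2)/C=C\c2ccc(OCc3ccccc3)cc2)c(/C=N/O)c1OCc1ccccc1 | intermediate
14 | 4,6-bis(benzyloxy)-2-{[(1S,2Z)-1-(benzyloxy)-3-[4-(benzyloxy)phenyl]prop-2-en-1-yl]oxy}-5-methoxy-3-methylbenzonitrile N-oxide | COc1c(OCc2ccccc2)c(C)c(O[C@H](OCc2ccccc2)/C=C\c2ccc(OCc3ccccc3)cc2)c(C#[N+][O-])c1OCc1ccccc1 | intermediate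
15 | (3S,3aR,4S)-4,7,9-tris(benzyloxy)-3-[4-(benzyloxy)phenyl]-8-methoxy-6-methyl-3a,4-dihydro-3H-chromeno[4,3-c][1,2]oxazole | COc1c(OCc3ccccc3)c(C)c2c(c1OCc1ccccc1)C1=NO[C@H](c3ccc(OCc4ccccc4)cc3)[C@@H]1[C@@H](OCc1ccccc1)O2 | intermediate
16 | (2S,3R)-2,5,7-tris(benzyloxy)-3-{(S)-[4-(benzyloxy)phenyl](hydroxy)methyl}-6-methoxy-8-methylchroman-4-imine | COc1c(OCc3ccccc3)c(C)c2c(c1OCc1ccccc1)C(=N)[C@H]([C@H](O)c1ccc(OCc3ccccc3)cc1)[C@@H](OCc1ccccc1)O2 | intermediate
17 | (2S,3R)-2,5,7-tris(benzyloxy)-3-{(S)-[4-(benzyloxy)phenyl](hydroxy)methyl}-6-methoxy-8-methylchroman-4-one | COc1c(OCc3ccccc3)c(C)c2c(c1OCc1ccccc1)C(=O)[C@H]([C@H](O)c1ccc(OCc3ccccc3)cc1)[C@@H](OCc1ccccc1)O2 | intermediate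
18 | (2S,3R)-2,5,7-trihydroxy-3-[(S)-hydroxy(4-hydroxyphenyl)methyl]-6-methoxy-8-methylchroman-4-one | COc1c(O)c(C)c2c(c1O)C(=O)[C@H]([C@H](O)c1ccc(O)cc1)[C@@H](O)O2 | target

**Totals**
Total steps: 10. Longest linear sequence: 9 (1 → 3 → 4 → 5 → 6 → 9 → 11 → 12 → 15 → 18).

**Steps most likely to fail, with fallbacks**

Step 6 (asymmetric hydroalkoxylation). The nucleophile is a hindered phenol chelated to its aldehyde, so both rate and ee are uncertain. The fallback sets out from 6 and comes back at 9, and swaps the roles so that the hindered oxygen is attached by plain SN2 and an unhindered alcohol is the pronucleophile. Phenol 6 is O-propargylated (propargyl bromide, K2CO3, DMF) to 4,6-bis(benzyloxy)-5-methoxy-3-methyl-2-(prop-2-yn-1-yloxy)benzaldehyde F1. This is isomerised (KOtBu cat., THF) to the aryloxyallene 4,6-bis(benzyloxy)-5-methoxy-3-methyl-2-(propa-1,2-dien-1-yloxy)benzaldehyde F2. Pd/Trost-ligand hydroalkoxylation of F2 with benzyl alcohol then gives 9, with the ligand antipode chosen again for the S acetal.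

Step 9 (oxime / nitrile oxide / cycloaddition). The Z-disubstituted olefin may cyclise slowly, and hypochlorite may attack the electron-rich styrene. The fallback sets out from 12 and comes back at 15, and closes the same two rings without an oxidant present. The oxime 13 is isolated and heated (toluene, 110 °C); 1,2-prototropy gives the NH-nitrone, which undergoes intramolecular oxime–olefin cycloaddition under the same A(1,3) control to the cis-fused (3S,3aR,4S,9bR)-4,7,9-tris(benzyloxy)-3-[4-(benzyloxy)phenyl]-8-methoxy-6-methyl-1,3a,4,9b-tetrahydro-3H-chromeno[4,3-c][1,2]oxazole F3. N-Chlorination (NCS, CH2Cl2, 0 °C) gives (3S,3aR,4S,9bR)-4,7,9-tris(benzyloxy)-3-[4-(benzyloxy)phenyl]-1-chloro-8-methoxy-6-methyl-1,3a,4,9b-tetrahydro-3H-chromeno[4,3-c][1,2]oxazole F4, and DBU dehydrochlorination gives 15.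

Step 10 (global hydrogenation). Pd may hydrogenolyse the benzylic carbinol C–O bond once the aldol is unmasked, and the lactol may dehydrate to the chromone. The fallback sets out from 15 and comes back at 18, deprotecting without reduction first and unmasking the aldol last. BCl3 with pentamethylbenzene (CH2Cl2, −78 °C, aqueous quench) removes all four benzyl groups while the isoxazoline still masks the aldol, giving (3S,3aR,4S)-3-(4-hydroxyphenyl)-8-methoxy-6-methyl-3a,4-dihydro-3H-chromeno[4,3-c][1,2]oxazole-4,7,9-triol F5. Raney Ni/H2/B(OH)3 alone then cleaves the N–O bond to give 18, so the free benzylic alcohol never meets palladium.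

**Further compounds**
F1 | step 6 | 4,6-bis(benzyloxy)-5-methoxy-3-methyl-2-(prop-2-yn-1-yloxy)benzaldehyde | COc1c(OCc2ccccc2)c(C)c(OCC#C)c(C=O)c1OCc1ccccc1
F2 | step 6 | 4,6-bis(benzyloxy)-5-methoxy-3-methyl-2-(propa-1,2-dien-1-yloxy)benzaldehyde | COc1c(OCc2ccccc2)c(C)c(OC=C=C)c(C=O)c1OCc1ccccc1
F3 | step 9 | (3S,3aR,4S,9bR)-4,7,9-tris(benzyloxy)-3-[4-(benzyloxy)phenyl]-8-methoxy-6-methyl-1,3a,4,9b-tetrahydro-3H-chromeno[4,3-c][1,2]oxazole | COc1c(OCc3ccccc3)c(C)c2c(c1OCc1ccccc1)[C@@H]1NO[C@H](c3ccc(OCc4ccccc4)cc3)[C@@H]1[C@@H](OCc1ccccc1)O2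
F4 | step 9 | (3S,3aR,4S,9bR)-4,7,9-tris(benzyloxy)-3-[4-(benzyloxy)phenyl]-1-chloro-8-methoxy-6-methyl-1,3a,4,9b-tetrahydro-3H-chromeno[4,3-c][1,2]oxazole | COc1c(OCc3ccccc3)c(C)c2c(c1OCc1ccccc1)[C@@H]1N(Cl)O[C@H](c3ccc(OCc4ccccc4)cc3)[C@@H]1[C@@H](OCc1ccccc1)O2
F5 | step 10 | (3S,3aR,4S)-3-(4-hydroxyphenyl)-8-methoxy-6-methyl-3a,4-dihydro-3H-chromeno[4,3-c][1,2]oxazole-4,7,9-triol | COc1c(O)c(C)c2c(c1O)C1=NO[C@H](c3ccc(O)cc3)[C@@H]1[C@@H](O)O2
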